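**Strategy.** The enedione ring (C1(=O)–C2H=C3H–C4(=O), fused at C4a/C8a) is unsubstituted and symmetric, and its fusion carbons are flanked by the para oxygens at C5 (OMe) and C8 (OH). It is therefore built last, from a 3,6-dialkoxybenzyne and 2-methoxyfuran. One aryne Diels–Alder reaction forms both the C4a–C4 and C8a–C1 bonds; the bridged ketal opens to a 4-methoxy-1-naphthol, and PhI(OAc)2 unveils the quinone. Either cycloaddition regiochemistry gives the same ring. The precursor is an aryl bromide from gentisaldehyde that already carries the (R)-carbinol side chain and a MOM ether; LDA removes the one C–H between bromine and OMOM.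

Key step: step 6

Remark: locants follow the product naphthalene-1,4-dione (C1/C4 carbonyls, C5 OMe, C6 side chain, C8 OH); the side-chain carbinol is (R) throughout (O > aryl > CH2 > H).

**Step 1**
Reactants: 1 2,5-dihydroxybenzaldehyde; 2 chloromethyl methyl ether
Product: 3 2-hydroxy-5-(methoxymethoxy)benzaldehyde
Conditions: MOMCl (1.05 equiv), i-Pr2NEt, CH2Cl2, 0 °C
Reagents that add atoms: chloromethyl methyl ether, COCCl
Why: O-alkylation (MOM protection) should occur at the free 5-OH, because the 2-OH is tied up in a hydrogen bond to the aldehyde and is the poorer nucleophile.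

**Step 2**
Reactants: 3 2-hydroxy-5-(methoxymethoxy)benzaldehyde; 4 N-bromosuccinimide
Product: 5 3-bromo-2-hydroxy-5-(methoxymethoxy)benzaldehyde
Conditions: NBS (1.05 equiv), MeCN, 0 °C to rt
Reagents that add atoms: N-bromosuccinimide, O=C1CCC(=O)N1Br
Why: Electrophilic aromatic bromination should go to C3, the only open position ortho to the free phenol (para is blocked) and meta to the deactivating aldehyde, under neutral conditions that spare the MOM acetal.

**Step 3**
Reactants: 5 3-bromo-2-hydroxy-5-(methoxymethoxy)benzaldehyde; 6 iodomethane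
Product: 7 3-bromo-2-methoxy-5-(methoxymethoxy)benzaldehyde
Conditions: MeI, K2CO3, DMF, rt
Reagents that add atoms: iodomethane, CI
Why: Williamson etherification of the acidic salicylaldehyde phenoxide fixes the future C5 methyl ether and differentiates the two ring oxygens.

**Step 4**
Reactants: 7 3-bromo-2-methoxy-5-(methoxymethoxy)benzaldehyde; 8 lIpc2B(allyl), the B-allyldiisopinocampheylborane derived from (−)-α-pinene
Product: 10 (1R)-1-[3-bromo-2-methoxy-5-(methoxymethoxy)phenyl]but-3-en-1-ol, via borinate ester 9 (not isolated)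
Conditions: lIpc2B(allyl) (1.2 equiv), Et2O, −78 °C; then NaOH, H2O2, 0 °C to rt
Reagents that add atoms: lIpc2B(allyl), C=CCB([C@H]1C[C@H]2C[C@@H]([C@@H]1C)C2(C)C)[C@H]1C[C@H]2C[C@@H]([C@@H]1C)C2(C)C
Why: Brown asymmetric allylboration through a closed chair transition state, in which the isopinocampheyl groups from (−)-α-pinene should deliver allyl to the Re face of the aryl aldehyde and so set the (R)-carbinol.

**Step 5**
Reactants: 10 (1R)-1-[3-bromo-2-methoxy-5-(methoxymethoxy)phenyl]but-3-en-1-ol; 11 2-methylbut-2-ene
Product: 12 (1R)-1-[3-bromo-2-methoxy-5-(methoxymethoxy)phenyl]-4-methylpent-3-en-1-ol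
Conditions: Grubbs II (5 mol%), 2-methylbut-2-ene/CH2Cl2, 40 °C
Reagents that add atoms: 2-methylbut-2-ene, CC=C(C)C
Why: Olefin cross-metathesis with excess 2-methylbut-2-ene should convert the terminal vinyl group into the prenyl-type trisubstituted alkene without touching the carbinol centre, the aryl bromide or the MOM ether.

**Step 6**
Reactants: 12 (1R)-1-[3-bromo-2-methoxy-5-(methoxymethoxy)phenyl]-4-methylpent-3-en-1-ol; 13 2-methoxyfuran
Product: 19 6-[(1R)-1-hydroxy-4-methylpent-3-en-1-yl]-5-methoxy-8-(methoxymethoxy)naphthalene-1,4-dione, via aryne 14 (not isolated), via cycloadduct 15 (not isolated), via regioisomeric cycloadduct 16 (not isolated), via methoxynaphthol 17 (not isolated), via regioisomeric methoxynaphthol 18 (not isolated)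
Conditions: LDA (commercial solution, 3.5 equiv), 2-methoxyfuran (8 equiv), THF, −78 °C to rt; aq. NH4Cl; crude naphthols (not purified), PhI(OAc)2 (1.3 equiv), MeCN/H2O, 0 °C
Reagents that add atoms: 2-methoxyfuran, COc1ccco1; water, O
Why: LDA first forms the lithium alkoxide and then removes the only hydrogen ortho to bromine (also acidified and directed by the OMOM group), and loss of LiBr on warming should give the 3,6-dialkoxybenzyne 14. The aryne is trapped by 2-methoxyfuran in a concerted aryne Diels–Alder reaction, an intermolecular [4+2] annulation that closes the new six-membered carbocycle by forming the C4a–C4 and C8a–C1 bonds at once, with a transient 1,4-oxygen bridge. The bridged ketals 15/16 open through the methoxy-stabilised oxocarbenium ion and aromatise to the 4-methoxy-1-naphthols 17/18; PhI(OAc)2 then oxidises the free naphthol, water adds at the methoxy-bearing para carbon and methanol is expelled to give the quinone. The closest known reaction type is the aryne/2-alkoxyfuran cycloaddition with ring opening to 4-alkoxy-1-naphthols, followed by hypervalent-iodine oxidative demethylation to 1,4-naphthoquinones. No stereocentre from the cycloaddition survives (the bridgehead centres of 15/16 are lost on aromatisation), and the (R)-carbinol is carried through untouched as its alkoxide. Site selectivity in aryne formation is secured because bromine has a single ortho hydrogen; cycloaddition regiochemistry is irrelevant because both isomers converge on the same symmetric enedione ring; and chemoselective oxidation is secured because PhI(OAc)2 reacts only at the free naphthol and should leave the dialkoxy ring and the alkene alone.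

**Step 7**
Reactants: 19 6-[(1R)-1-hydroxy-4-methylpent-3-en-1-yl]-5-methoxy-8-(methoxymethoxy)naphthalene-1,4-dione; 20 3-methylbut-2-enoic acid
Product: 21 (1R)-1-[5-methoxy-8-(methoxymethoxy)-1,4-dioxo-1,4-dihydronaphthalen-6-yl]-4-methylpent-3-en-1-yl 3-methylbut-2-enoate
Conditions: DCC (1.5 equiv), DMAP (0.2 equiv), CH2Cl2, 0 °C to rt
Reagents that add atoms: 3-methylbut-2-enoic acid, CC(C)=CC(=O)O
Why: Steglich esterification acylates the only free hydroxyl at oxygen, so the C–O bond of the stereocentre is not broken and the (R) configuration should be retained.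

**Step 8**
Reactants: 21 (1R)-1-[5-methoxy-8-(methoxymethoxy)-1,4-dioxo-1,4-dihydronaphthalen-6-yl]-4-methylpent-3-en-1-yl 3-methylbut-2-enoate
Product: 22 (1R)-1-(8-hydroxy-5-methoxy-1,4-dioxo-1,4-dihydronaphthalen-6-yl)-4-methylpent-3-en-1-yl 3-methylbut-2-enoate (CNP0130192.1)
Conditions: TFA/CH2Cl2 (1:10), 0 °C; aq. NaHCO3
Reagents that add atoms: none
Why: Acid-mediated cleavage of the aryl MOM acetal should be fast because the departing phenol is hydrogen-bonded to the peri C1 carbonyl, while the benzylic ester sits on a ring deactivated by the para acyl group and should resist ionisation.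

**Compound list**

1 | 2,5-dihydroxybenzaldehyde | O=Cc1cc(O)ccc1O | starting material
2 | chloromethyl methyl ether | COCCl | starting material
3 | 2-hydroxy-5-(methoxymethoxy)benzaldehyde | COCOc1ccc(O)c(C=O)c1 | intermediate
4 | N-bromosuccinimide | O=C1CCC(=O)N1Br | starting material
5 | 3-bromo-2-hydroxy-5-(methoxymethoxy)benzaldehyde | COCOc1cc(Br)c(O)c(C=O)c1 | intermediate
6 | iodomethane | CI | starting material
7 | 3-bromo-2-methoxy-5-(methoxymethoxy)benzaldehyde | COCOc1cc(Br)c(OC)c(C=O)c1 | intermediate
8 | lIpc2B(allyl), B-allyldiisopinocampheylborane derived from (−)-α-pinene | C=CCB([C@H]1C[C@H]2C[C@@H]([C@@H]1C)C2(C)C)[C@H]1C[C@H]2C[C@@H]([C@@H]1C)C2(C)C | starting material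
9 | diisopinocampheylborinate ester of 10 (formed in step 4) | COCOc1cc(Br)c(OC)c([C@@H](CC=C)OB([C@H]2C[C@H]3C[C@@H]([C@@H]2C)C3(C)C)[C@H]2C[C@H]3C[C@@H]([C@@H]2C)C3(C)C)c1 | intermediate
10 | (1R)-1-[3-bromo-2-methoxy-5-(methoxymethoxy)phenyl]but-3-en-1-ol | COCOc1cc(Br)c(OC)c([C@@H](CC=C)O)c1 | intermediate
11 | 2-methylbut-2-ene | CC=C(C)C | starting material
12 | (1R)-1-[3-bromo-2-methoxy-5-(methoxymethoxy)phenyl]-4-methylpent-3-en-1-ol | COCOc1cc(Br)c(OC)c([C@@H](CC=C(C)C)O)c1 | intermediate
13 | 2-methoxyfuran | COc1ccco1 | starting material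
14 | lithium (1R)-1-[2-methoxy-5-(methoxymethoxy)-3,4-didehydrophenyl]-4-methylpent-3-en-1-olate (aryne, formed in step 6) | COCOC1=CC([C@@H](CC=C(C)C)[O-])=C(OC)C#C1.[Li+] | intermediate
15 | lithium (1R)-1-[4,5-dimethoxy-8-(methoxymethoxy)-1,4-dihydro-1,4-epoxynaphthalen-6-yl]-4-methylpent-3-en-1-olate (cycloadduct, formed in step 6) | COCOc1cc([C@@H](CC=C(C)C)[O-])c(OC)c2c1C1C=CC2(OC)O1.[Li+] | intermediate
16 | lithium (1R)-1-[1,5-dimethoxy-8-(methoxymethoxy)-1,4-dihydro-1,4-epoxynaphthalen-6-yl]-4-methylpent-3-en-1-olate (regioisomeric cycloadduct, formed in step 6) | COCOc1cc([C@@H](CC=C(C)C)[O-])c(OC)c2c1C1(OC)C=CC2O1.[Li+] | intermediate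
17 | 6-[(1R)-1-hydroxy-4-methylpent-3-en-1-yl]-4,5-dimethoxy-8-(methoxymethoxy)naphthalen-1-ol (formed in step 6) | COCOc1cc([C@@H](CC=C(C)C)O)c(OC)c2c(OC)ccc(O)c12 | intermediate
18 | 7-[(1R)-1-hydroxy-4-methylpent-3-en-1-yl]-4,8-dimethoxy-5-(methoxymethoxy)naphthalen-1-ol (formed in step 6) | COCOc1cc([C@@H](CC=C(C)C)O)c(OC)c2c(O)ccc(OC)c12 | intermediate
19 | 6-[(1R)-1-hydroxy-4-methylpent-3-en-1-yl]-5-methoxy-8-(methoxymethoxy)naphthalene-1,4-dione | COCOc1cc([C@@H](CC=C(C)C)O)c(OC)c2c1C(=O)C=CC2=O | intermediate
20 | 3-methylbut-2-enoic acid | CC(C)=CC(=O)O | starting material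
21 | (1R)-1-[5-methoxy-8-(methoxymethoxy)-1,4-dioxo-1,4-dihydronaphthalen-6-yl]-4-methylpent-3-en-1-yl 3-methylbut-2-enoate | COCOc1cc([C@@H](CC=C(C)C)OC(=O)C=C(C)C)c(OC)c2c1C(=O)C=CC2=O | intermediate
22 | (1R)-1-(8-hydroxy-5-methoxy-1,4-dioxo-1,4-dihydronaphthalen-6-yl)-4-methylpent-3-en-1-yl 3-methylbut-2-enoate (CNP0130192.1) | COc1c([C@@H](CC=C(C)C)OC(=O)C=C(C)C)cc(O)c2c1C(=O)C=CC2=O | target

**Total step count:** 8
**Longest linear sequence:** 8 steps (fully linear from 1)

**Steps most likely to fail**

Step 6. The aryne may be intercepted by diisopropylamine or lithium amide, or 2-methoxyfuran may be metalated and consumed, before cycloaddition takes place. In the oxidation stage the electron-rich methoxynaphthols may also couple oxidatively to binaphthyl dimers instead of giving the quinone. The fallback sets out from 12 and generates the same aryne (LDA, THF, −78 °C to rt) in furan as co-solvent, the most dependable aryne trap. This should give the isolable (1R)-1-[5-methoxy-8-(methoxymethoxy)-1,4-dihydro-1,4-epoxynaphthalen-6-yl]-4-methylpent-3-en-1-ol F1. Catalytic PPTS in CH2Cl2 should isomerise it to the regioisomeric 1-naphthols 7-[(1R)-1-hydroxy-4-methylpent-3-en-1-yl]-8-methoxy-5-(methoxymethoxy)naphthalen-1-ol F2 and 6-[(1R)-1-hydroxy-4-methylpent-3-en-1-yl]-5-methoxy-8-(methoxymethoxy)naphthalen-1-ol F3. Both are then oxidised at the free para position with Fremy's salt (KH2PO4 buffer, acetone/H2O), which comes back to the route at 19.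

Step 8. Under acid the benzylic C–O bond of the ester may ionise (loss or racemisation of the senecioate), or acid may add to the trisubstituted alkenes before the MOM acetal is cleaved. The fallback sets out from 19 and removes the MOM group first (TFA/CH2Cl2, 0 °C, or 1 M HCl in THF/MeOH) to give 8-hydroxy-6-[(1R)-1-hydroxy-4-methylpent-3-en-1-yl]-5-methoxynaphthalene-1,4-dione F4. Only the side-chain alcohol is then acylated with 20 (DCC, catalytic DMAP, CH2Cl2, 0 °C), relying on the low nucleophilicity of the peri phenol that is hydrogen-bonded to the C1 carbonyl. This comes back at 22, and the ester never meets acid.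

Step 1. Site selectivity between the two phenols may be lost, through etherification of the chelated 2-OH or of both hydroxyls. The fallback sets out from 1 and protects both phenols (MOMCl, NaH, DMF) as 2,5-bis(methoxymethoxy)benzaldehyde F5. Only the MOM group ortho to the aldehyde is then removed by chelation-assisted cleavage (MgBr2·OEt2, Et2O/CH2Cl2), which comes back at 3.

**Further compounds**

F1 | step 6 | (1R)-1-[5-methoxy-8-(methoxymethoxy)-1,4-dihydro-1,4-epoxynaphthalen-6-yl]-4-methylpent-3-en-1-ol | COCOc1cc([C@@H](CC=C(C)C)O)c(OC)c2c1C1C=CC2O1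
F2 | step 6 | 7-[(1R)-1-hydroxy-4-methylpent-3-en-1-yl]-8-methoxy-5-(methoxymethoxy)naphthalen-1-ol | COCOc1cc([C@@H](CC=C(C)C)O)c(OC)c2c(O)cccc12
F3 | step 6 | 6-[(1R)-1-hydroxy-4-methylpent-3-en-1-yl]-5-methoxy-8-(methoxymethoxy)naphthalen-1-ol | COCOc1cc([C@@H](CC=C(C)C)O)c(OC)c2cccc(O)c12
F4 | step 8 | 8-hydroxy-6-[(1R)-1-hydroxy-4-methylpent-3-en-1-yl]-5-methoxynaphthalene-1,4-dione | COc1c([C@@H](CC=C(C)C)O)cc(O)c2c1C(=O)C=CC2=O
F5 | step 1 | 2,5-bis(methoxymethoxy)benzaldehyde | COCOc1ccc(OCOC)c(C=O)c1
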